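Readings and results stem from a simulated flask for substances that don't exist.

The south-east run is the very flask asked about, but it stops at 60.0 s, far earlier than the 12 min allowed, so the peak has to be bracketed from what it shows.

- south-east: starting material 1.5 M; reagent in the second phase 1.5 equiv; protic impurity 0.30 M; the very flask that is asked about, followed so far
- flask: starting material 1.5 M; reagent in the second phase 1.50 equiv; protic impurity 0.300 M; time 12 min; volume of the second phase over the first 1.0

south-east run (percent of the starting material charged): time / s: target / % = 10.0: 12.1; 15.0: 17.5; 25.0: 27.7; 40.0: 41.4; 60.0: 52.6

(scatter of a reading: 1 percentage point)

- time, not beyond 12 min, at which the flask holds most target
- the amount of target, in percent of the starting material charged, at that time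

- amounts and yields of target count product in the second phase too
- in the second phase: reagent in the second phase, product in the second phase; everything else is in the first
- charges count per volume of the first phase; a concentration in a rate is the amount of a species over the volume of its own phase; every rate counts per litre of the first phase
- candidate steps: reagent in the reaction phase <-> reagent in the second phase; starting material + reagent in the reaction phase -> target; target <-> product in the second phase; target -> decomposed product; starting material + protic impurity -> quenched substrate
- the earlier runs hold the two phases in the same ratio of volumes as the flask asked about

From below, the flask has already read 52.6 % of target at 60.0 s and is still rising, so its best stands above that reading, within scatter, and comes later. From above, the first bound is the 100 % charged. The protic impurity at 0.300 M against 1.5 M of starting material tightens this to 80.0 % if it consumes its charge mole for mole: this is the ceiling C, the fraction of starting material left for target once the protic impurity has taken its share. Continuing the last slope of the readings, target reaches C at about 1.82 min. This reckoning, an estimate and not a bound, puts the peak near that time, and the bracket on the best amount stands between 52.6 % and C.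

The forecast gives 82 % at 6 min, above C and later than that time, on the ground that “Decomposition is invisible in these data”.

The flask gives 62.4 % at 1.53 min, inside the bracket.

    reagent in the reaction phase ⇌ reagent in the second phase, rate k1*([reagent in the reaction phase] - [reagent in the second phase]/K1) per volume of the first phase (partition coefficient = 0.990, kL = 0.00900 s⁻¹)
    starting material + reagent in the reaction phase → target (k = 1.70 M⁻¹ s⁻¹)
    target ⇌ product in the second phase, rate k3*([target] - [product in the second phase]/K3) per volume of the first phase (partition coefficient = 0.370, kL = 0.0110 s⁻¹)
    target → decomposed product (k = 0.00520 s⁻¹)
    starting material + protic impurity → quenched substrate (k = 0.130 M⁻¹ s⁻¹)

At that time quenched substrate stands at 20.0 %, and target, decomposed product and starting material sum to 80.0 %, close to C. Half of the turnover to target is done by 0.588 min, earlier than half of the decomposition at 3.29 min. Reaction-phase target is made 1.97 times faster than it is used up at 0.896 min, but that ratio is 0.297 at 12.0 min. The neighbouring flask with 0.51 M of protic impurity has C at 66.0 %, and its highest target is 54.0 %.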